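The C13(OAc)–C11=C7–C8(O-acyl) unit, which straddles the butenolide and the ten-membered ring, is read as the trace of dioxygen added across an s-cis C13=C11–C7=C8 diene. That diene is made by ring-closing enyne metathesis between a C7≡C11 alkyne and a C8 vinyl group. In one operation the key step closes the ten-membered carbocycle through the new C7=C8 bond and moves the vinyl CH2 onto C11, where it becomes C13. Its precursor is an open-chain enyne built from geranyl acetate that already carries both trans-oxiranes and the C6 carbinol, with one terminal alkene and one internal alkyne as its only metathesis-active groups.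

Key step: step 8

Numbering remark: atom labels follow germacranolide numbering (C1–C10 ring carbons, C11 lactone α-carbon, C12 lactone carbonyl, C13 the CH2OAc carbon, C14 the methyl on C10, C15 the methyl on C4).
Assumption on step 6: (S,S)-ProPhenol is taken to deliver the alkynyl group to the enal face that gives the R carbinol; the sense is checked on the first run by Mosher ester analysis and the (R,R) ligand is used if it is opposite.
Assumption on step 11: singlet oxygen is drawn as adding to the diene face that carries H6, away from the ten-membered loop (8R endoperoxide); C8 is erased in step 14, so the route does not depend on this.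

Step 1
Reactants: 1 geranyl acetate, (2E)-3,7-dimethylocta-2,6-dien-1-yl acetate
Product: 2 (2E,6E)-8-hydroxy-3,7-dimethylocta-2,6-dien-1-yl acetate
Conditions: SeO2 (cat.), t-BuOOH, salicylic acid (cat.), CH2Cl2, rt
Reagents that add atoms: tert-butyl hydroperoxide, CC(C)(C)OO (oxygen relayed through SeO2)
Why: Catalytic SeO2 allylic oxidation (ene reaction, then [2,3]-sigmatropic shift) is selective for the E-methyl group of the terminal trisubstituted alkene, the alkene next to the acetate being deactivated.

Step 2
Reactants: 2 (2E,6E)-8-hydroxy-3,7-dimethylocta-2,6-dien-1-yl acetate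
Product: 3 (2E,6E)-8-bromo-3,7-dimethylocta-2,6-dien-1-yl acetate
Conditions: CBr4, PPh3, CH2Cl2, 0 °C
Reagents that add atoms: carbon tetrabromide, BrC(Br)(Br)Br
Why: Appel bromination displaces the activated primary allylic oxygen by SN2 at CH2, without allylic transposition or loss of the 6E geometry, and leaves the acetate alone.

Step 3
Reactants: 3 (2E,6E)-8-bromo-3,7-dimethylocta-2,6-dien-1-yl acetate; 4 tributyl(vinyl)stannane
Product: 5 (2E,6E)-3,7-dimethyldeca-2,6,9-trien-1-yl acetate
Conditions: Pd2(dba)3 (2.5 mol %), AsPh3 (10 mol %), THF, 50 °C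
Reagents that add atoms: none
Why: Stille allyl–vinyl coupling: zerovalent palladium inserts into the allylic C–Br bond much faster than into the allylic acetate, and vinyl transfer to the less hindered terminus of the π-allyl gives the skipped diene with the E geometry kept.

Step 4
Reactants: 5 (2E,6E)-3,7-dimethyldeca-2,6,9-trien-1-yl acetate
Product: 6 (2E,6E)-3,7-dimethyldeca-2,6,9-trien-1-ol
Conditions: K2CO3 (0.2 equiv), MeOH, rt
Reagents that add atoms: none
Why: Base-catalysed transesterification with methanol removes the acetate and cannot move the skipped or trisubstituted alkenes.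

Step 5
Reactants: 6 (2E,6E)-3,7-dimethyldeca-2,6,9-trien-1-ol
Product: 7 (2E,6E)-3,7-dimethyldeca-2,6,9-trienal
Conditions: MnO2 (excess), CH2Cl2, rt
Reagents that add atoms: none
Why: MnO2 oxidises only the allylic alcohol, stops at the enal and does not isomerise the 2E alkene.

Step 6
Reactants: 7 (2E,6E)-3,7-dimethyldeca-2,6,9-trienal; 8 tert-butyldimethyl(prop-2-yn-1-yloxy)silane
Product: 10 (4R,5E,9E)-1-(tert-butyldimethylsilyloxy)-6,10-dimethyltrideca-5,9,12-trien-2-yn-4-ol, via alkynyl(methyl)zinc 9 (not isolated)
Conditions: Me2Zn (3 equiv), (S,S)-ProPhenol (20 mol %), Ph3P=O (40 mol %), toluene, 0 to 4 °C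
Reagents that add atoms: none
Why: ProPhenol–zinc catalysed asymmetric alkynylation: the dinuclear zinc–ProPhenol complex binds the enal and the alkynylzinc 9 formed from 8 and Me2Zn and delivers the alkynyl group to one aldehyde face, so the ligand sets C6 (chain C4) as R.

Step 7
Reactants: 10 (4R,5E,9E)-1-(tert-butyldimethylsilyloxy)-6,10-dimethyltrideca-5,9,12-trien-2-yn-4-ol
Product: 11 (4S,5R,6R,9R,10R)-1-(tert-butyldimethylsilyloxy)-5,6:9,10-diepoxy-6,10-dimethyltridec-12-en-2-yn-4-ol (germacrane labels 6S, 4R,5R, 1R,10R)
Conditions: D-fructose-derived Shi ketone (1,2:4,5-di-O-isopropylidene-β-D-erythro-2,3-hexodiulo-2,6-pyranose, 0.6 equiv), KHSO5 (as Oxone), K2CO3, Bu4NHSO4 (cat.), Na2B4O7 buffer (pH 10.5), MeCN–CH2(OMe)2–H2O, 0 °C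
Reagents that add atoms: potassium peroxymonosulfate, [K+].[O-]S(=O)(=O)OO
Why: Shi epoxidation: the dioxirane of the D-fructose ketone epoxidises both E-trisubstituted alkenes through the spiro transition state to the R,R oxirane at C1/C10 and at C4/C5, while the monosubstituted vinyl group and the alkyne are far less reactive; at C4=C5 the catalyst face is also the threo face favoured by the C6 carbinol under allylic 1,3-strain, and C6 is untouched (its descriptor becomes S by priority only).

Step 8
Reactants: 11 (4S,5R,6R,9R,10R)-1-(tert-butyldimethylsilyloxy)-5,6:9,10-diepoxy-6,10-dimethyltridec-12-en-2-yn-4-ol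
Product: 12 (6S,7Z)-12-(tert-butyldimethylsilyloxy)-1R,10R:4R,5R-diepoxygermacra-7,11(13)-dien-6-ol (ten-membered ring; C7 carries the 3-silyloxyprop-1-en-2-yl group C11(=C13H2)C12H2OSi)
Conditions: second-generation Hoveyda–Grubbs catalyst (H2IMes)Cl2Ru(=CH-C6H4-2-OiPr) (10 mol %, two portions), ethylene (1 atm), toluene (2 mM), 80 °C
Reagents that add atoms: none
Why: Ring-closing enyne metathesis: the ruthenium methylidene exchanges with the only alkene of 11 to give the C8 alkylidene, which adds across the C7≡C11 alkyne with C8 bonding to C7 and ruthenium to C11, and the ruthenacyclobutene opens to a C11 vinylcarbene that is released as the C11=C13H2 methylene by ethylene or by the vinyl group of a second molecule of 11. The closest known reaction type is exo-mode ring-closing enyne metathesis to 1-vinylcycloalkenes, documented for medium rings of up to eleven members and for alkynes with propargylic oxygen. The ten-membered carbocycle is the only ring closed, in the exo mode (10-exo-dig, only C7 of the alkyne enters the ring). No stereocentre is created; the new C7=C8 bond is expected ring-cis (7Z), the lower-strain way for the ten-atom tether to bridge C7 and C8 in the metallacycle, which also puts C9 outward on the diene terminus as step 11 requires. The step needs exo over endo (eleven-membered) closure and cyclisation over dimerisation: the first is secured by ruthenium ending on the less hindered C11 (CH2OSi) instead of C7 next to the carbinol, the second by 2 mM dilution and the chain bend imposed by the two trans-oxiranes, and 11 has exactly one alkene and one alkyne, so no olefin metathesis competes. Trading an alkyne π bond for a conjugated diene makes the closure exergonic and irreversible, unlike diene metathesis to a medium ring.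

Step 9
Reactants: 12 (6S,7Z)-12-(tert-butyldimethylsilyloxy)-1R,10R:4R,5R-diepoxygermacra-7,11(13)-dien-6-ol
Product: 13 (6S,7Z)-1R,10R:4R,5R-diepoxygermacra-7,11(13)-diene-6,12-diol
Conditions: Bu4NF, AcOH (1:1), THF, 0 °C to rt
Reagents that add atoms: none
Why: Fluoride cleaves the primary silyl ether, and acetic acid buffering keeps the medium non-basic so that the oxiranes and the epoxy alcohol (Payne rearrangement) are not disturbed.

Step 10
Reactants: 13 (6S,7Z)-1R,10R:4R,5R-diepoxygermacra-7,11(13)-diene-6,12-diol
Product: 16 (6S,7Z)-1R,10R:4R,5R-diepoxygermacra-7,11(13)-dien-12,6-olide, via hydroxy enal 14 (not isolated), via lactol 15 (not isolated)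
Conditions: TEMPO (0.2 equiv), PhI(OAc)2 (2.5 equiv), CH2Cl2, rt
Reagents that add atoms: none
Why: TEMPO/PhI(OAc)2 oxidative lactonisation: the oxoammonium ion oxidises the primary allylic alcohol much faster than the secondary C6 carbinol, O6 traps the enal 14 as the five-membered lactol 15, and further oxidation gives the γ-lactone, which locks the diene s-cis.

Step 11
Reactants: 16 (6S,7Z)-1R,10R:4R,5R-diepoxygermacra-7,11(13)-dien-12,6-olide
Product: 17 (6S,8R)-1R,10R:4R,5R-diepoxy-8,13-epidioxygermacr-7(11)-en-12,6-olide (3,6-dihydro-1,2-dioxine fused to the butenolide)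
Conditions: O2, tetraphenylporphyrin (cat.), visible light, CH2Cl2, −20 °C
Reagents that add atoms: dioxygen, O=O
Why: Singlet-oxygen [4+2] cycloaddition (photooxygenation) onto the s-cis-locked 1,2-bis(alkylidene) diene forms the C13–O and C8–O bonds and shifts the alkene to C7=C11; attack on the H6 face away from the loop is expected to give 8R, a centre that is erased in step 14.

Step 12
Reactants: 17 (6S,8R)-1R,10R:4R,5R-diepoxy-8,13-epidioxygermacr-7(11)-en-12,6-olide
Product: 18 (6S,8R)-1R,10R:4R,5R-diepoxy-8,13-dihydroxygermacr-7(11)-en-12,6-olide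
Conditions: thiourea (1.2 equiv), MeOH, 0 °C to rt
Reagents that add atoms: none
Why: Thiourea reduces the O–O bond of the endoperoxide to the cis-2-ene-1,4-diol under neutral conditions that leave the oxiranes, the butenolide and the C8 configuration unchanged.

Step 13
Reactants: 18 (6S,8R)-1R,10R:4R,5R-diepoxy-8,13-dihydroxygermacr-7(11)-en-12,6-olide
Product: 19 (6S,8R)-13-acetoxy-1R,10R:4R,5R-diepoxy-8-hydroxygermacr-7(11)-en-12,6-olide
Conditions: Ac2O (1.1 equiv), 2,4,6-collidine, CH2Cl2, −20 to 0 °C
Reagents that add atoms: acetic anhydride, CC(=O)OC(C)=O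
Why: With one equivalent of anhydride and a weak hindered base at low temperature the primary C13 alcohol is acylated much faster than the hindered secondary C8 alcohol.

Step 14
Reactants: 19 (6S,8R)-13-acetoxy-1R,10R:4R,5R-diepoxy-8-hydroxygermacr-7(11)-en-12,6-olide
Product: 20 (6S)-13-acetoxy-1R,10R:4R,5R-diepoxy-8-oxogermacr-7(11)-en-12,6-olide
Conditions: Dess–Martin periodinane (1.5 equiv), NaHCO3, CH2Cl2, 0 °C to rt
Reagents that add atoms: none
Why: Dess–Martin oxidation under NaHCO3 buffering gives the ketone under near-neutral conditions, which matters because 20 is a β,γ-epoxy ketone open to base-induced opening of the C1–C10 oxirane and is therefore taken on crude.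

Step 15
Reactants: 20 (6S)-13-acetoxy-1R,10R:4R,5R-diepoxy-8-oxogermacr-7(11)-en-12,6-olide
Product: 21 (6S,8S)-13-acetoxy-1R,10R:4R,5R-diepoxy-8-hydroxygermacr-7(11)-en-12,6-olide
Conditions: (R)-2-methyl-CBS-oxazaborolidine (0.5 equiv), catecholborane (2 equiv), toluene–CH2Cl2, −78 °C; then MeOH
Reagents that add atoms: none
Why: Corey–Bakshi–Shibata reduction: the (R)-oxazaborolidine binds the ketone with the α-branched alkenyl carbon C7 as the large group and delivers hydride to give 8S (the sense by which it gives (S)-1-phenylethanol from acetophenone), this being also the exposed face of the ring, and 1,2-reduction at −78 °C leaves lactone, acetate and oxiranes intact.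

Step 16
Reactants: 22 (R)-2-methylglycidol, [(2R)-2-methyloxiran-2-yl]methanol
Product: 23 (2S)-2-methyloxirane-2-carboxylic acid
Conditions: RuCl3·xH2O (2 mol %), NaIO4 (3 equiv), MeCN–EtOAc–H2O, 0 °C to rt
Reagents that add atoms: water, O (second carboxyl oxygen, through the aldehyde hydrate)
Why: RuO4 generated catalytically from RuCl3 and NaIO4 oxidises the primary alcohol to the acid without touching the oxirane or the quaternary centre, whose descriptor changes from R to S by priority only; the acid is used at once.

Step 17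
Reactants: 21 (6S,8S)-13-acetoxy-1R,10R:4R,5R-diepoxy-8-hydroxygermacr-7(11)-en-12,6-olide; 23 (2S)-2-methyloxirane-2-carboxylic acid
Product: 24 target CNP0289810.2, (6S,8S)-13-acetoxy-1R,10R:4R,5R-diepoxy-8-[(2S)-2-methyloxirane-2-carbonyloxy]germacr-7(11)-en-12,6-olide
Conditions: N,N'-diisopropylcarbodiimide (1.5 equiv), DMAP (0.2 equiv), CH2Cl2, 0 °C to rt
Reagents that add atoms: none
Why: Steglich esterification acylates the C8 alcohol with retention at C8 and at the non-enolisable quaternary centre of the acid, under conditions mild enough for the three oxiranes.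

Compound list
1 | geranyl acetate | CC(C)=CCC/C(C)=C/COC(C)=O | starting material
2 | (2E,6E)-8-hydroxy-3,7-dimethylocta-2,6-dien-1-yl acetate | OC/C(C)=C/CC/C(C)=C/COC(C)=O | intermediate
3 | (2E,6E)-8-bromo-3,7-dimethylocta-2,6-dien-1-yl acetate | BrC/C(C)=C/CC/C(C)=C/COC(C)=O | intermediate
4 | tributyl(vinyl)stannane | C=C[Sn](CCCC)(CCCC)CCCC | starting material
5 | (2E,6E)-3,7-dimethyldeca-2,6,9-trien-1-yl acetate | C=CC/C(C)=C/CC/C(C)=C/COC(C)=O | intermediate
6 | (2E,6E)-3,7-dimethyldeca-2,6,9-trien-1-ol | C=CC/C(C)=C/CC/C(C)=C/CO | intermediate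
7 | (2E,6E)-3,7-dimethyldeca-2,6,9-trienal | C=CC/C(C)=C/CC/C(C)=C/C=O | intermediate
8 | tert-butyldimethyl(prop-2-yn-1-yloxy)silane | C#CCO[Si](C)(C)C(C)(C)C | starting material
9 | methyl[3-(tert-butyldimethylsilyloxy)prop-1-yn-1-yl]zinc | C[Zn]C#CCO[Si](C)(C)C(C)(C)C | intermediate
10 | (4R,5E,9E)-1-(tert-butyldimethylsilyloxy)-6,10-dimethyltrideca-5,9,12-trien-2-yn-4-ol | C=CC/C(C)=C/CC/C(C)=C/[C@@H](O)C#CCO[Si](C)(C)C(C)(C)C | intermediate
11 | (4S,5R,6R,9R,10R)-1-(tert-butyldimethylsilyloxy)-5,6:9,10-diepoxy-6,10-dimethyltridec-12-en-2-yn-4-ol | C=CC[C@@]1(C)O[C@@H]1CC[C@@]1(C)O[C@@H]1[C@@H](O)C#CCO[Si](C)(C)C(C)(C)C | intermediate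
12 | (6S,7Z)-12-(tert-butyldimethylsilyloxy)-1R,10R:4R,5R-diepoxygermacra-7,11(13)-dien-6-ol | C=C(CO[Si](C)(C)C(C)(C)C)/C1=C/C[C@@]2(C)O[C@@H]2CC[C@@]2(C)O[C@@H]2[C@H]1O | intermediate
13 | (6S,7Z)-1R,10R:4R,5R-diepoxygermacra-7,11(13)-diene-6,12-diol | C=C(CO)/C1=C/C[C@@]2(C)O[C@@H]2CC[C@@]2(C)O[C@@H]2[C@H]1O | intermediate
14 | (6S,7Z)-1R,10R:4R,5R-diepoxy-6-hydroxygermacra-7,11(13)-dien-12-al | C=C(C=O)/C1=C/C[C@@]2(C)O[C@@H]2CC[C@@]2(C)O[C@@H]2[C@H]1O | intermediate
15 | 12,6-lactol of 14 (both C12 epimers) | C=C1/C2=C/C[C@@]3(C)O[C@@H]3CC[C@@]3(C)O[C@@H]3[C@H]2OC1O | intermediate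
16 | (6S,7Z)-1R,10R:4R,5R-diepoxygermacra-7,11(13)-dien-12,6-olide | C=C1/C2=C/C[C@@]3(C)O[C@@H]3CC[C@@]3(C)O[C@@H]3[C@H]2OC1=O | intermediate
17 | (6S,8R)-1R,10R:4R,5R-diepoxy-8,13-epidioxygermacr-7(11)-en-12,6-olide | O4CC1=C2[C@H](O4)C[C@@]3(C)O[C@@H]3CC[C@@]3(C)O[C@@H]3[C@H]2OC1=O | intermediate
18 | (6S,8R)-1R,10R:4R,5R-diepoxy-8,13-dihydroxygermacr-7(11)-en-12,6-olide | OCC1=C2[C@H](O)C[C@@]3(C)O[C@@H]3CC[C@@]3(C)O[C@@H]3[C@H]2OC1=O | intermediate
19 | (6S,8R)-13-acetoxy-1R,10R:4R,5R-diepoxy-8-hydroxygermacr-7(11)-en-12,6-olide | CC(=O)OCC1=C2[C@H](O)C[C@@]3(C)O[C@@H]3CC[C@@]3(C)O[C@@H]3[C@H]2OC1=O | intermediate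
20 | (6S)-13-acetoxy-1R,10R:4R,5R-diepoxy-8-oxogermacr-7(11)-en-12,6-olide | CC(=O)OCC1=C2C(=O)C[C@@]3(C)O[C@@H]3CC[C@@]3(C)O[C@@H]3[C@H]2OC1=O | intermediate
21 | (6S,8S)-13-acetoxy-1R,10R:4R,5R-diepoxy-8-hydroxygermacr-7(11)-en-12,6-olide | CC(=O)OCC1=C2[C@@H](O)C[C@@]3(C)O[C@@H]3CC[C@@]3(C)O[C@@H]3[C@H]2OC1=O | intermediate
22 | (R)-2-methylglycidol | OC[C@]1(C)CO1 | starting material
23 | (2S)-2-methyloxirane-2-carboxylic acid | OC(=O)[C@]1(C)CO1 | intermediate
24 | CNP0289810.2 | CC(=O)OCC1=C2[C@@H](OC(=O)[C@]3(C)CO3)C[C@@]3(C)O[C@@H]3CC[C@@]3(C)O[C@@H]3[C@H]2OC1=O | target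

Total step count: 17.
Longest linear sequence: 16 steps (steps 1 to 15 and step 17, from geranyl acetate).

Steps most likely to fail

1. Step 8. Oligomerisation or endo-mode closure to the eleven-membered ring may outrun the strained ten-membered exo closure. The alkyne may also be consumed by cross-metathesis with ethylene without ring closure, or the ring alkene may form with the E geometry. The fallback sets out from 11 and comes back at 16. It separates diene formation from ring closure. Ethylene–alkyne cross-metathesis of 11 with second-generation Grubbs catalyst (H2IMes)(PCy3)Cl2Ru(=CHPh) under ethylene in toluene at 80 °C, at normal concentration, should give the open-chain 2,3-disubstituted buta-1,3-diene F1 (the expected by-product of step 8 itself). Bu4NF/AcOH should then give the diene diol F2, and TEMPO/PhI(OAc)2 the 3,4-bis(methylene)butanolide F3, in which the lactone holds the C7 methylene rigidly. Diene ring-closing metathesis of F3 at high dilution with second-generation Hoveyda–Grubbs catalyst (H2IMes)Cl2Ru(=CH-C6H4-2-OiPr) would join the vinyl group to the electron-neutral C7 methylene, the carbonyl-conjugated C11 methylene being the poorer partner, and lead to 16 with loss of ethylene.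

2. Step 11. The ene reaction at the trisubstituted C7=C8 alkene (abstraction of H9 or H6) may compete with the cycloaddition. The carbonyl-conjugated diene may also react so slowly that photo-oxidative degradation takes over. The fallback sets out from 16 and comes back at 19, replacing the cycloaddition by epoxidation and allylic substitution. Dimethyldioxirane in acetone at −20 °C should epoxidise the electron-richer C7=C8 bond, and not the conjugated C11=C13 bond, from the exposed H6 face to give the spiro 7,8-oxirane F4. A Tsuji–Trost opening of this vinyl oxirane with Pd(PPh3)4 (cat.) and AcOH in THF should follow. The π-allyl carries the lactone carbonyl on its central carbon, as in Morita–Baylis–Hillman acetates, so acetate attacks the primary C13 terminus and gives the 13-acetoxy-8-hydroxy butenolide 19 directly. The two remote oxiranes are not allylic and are inert to zerovalent palladium.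

3. Step 15. The conformational bias of the medium ring may override the catalyst and give poor facial selectivity. Ketone 20 may also be lost beforehand through enolisation toward C9 and elimination that opens the C1–C10 oxirane. The fallback sets out from 19 and comes back at 24. Compound 19 already has the opposite (8R) configuration, so a Mitsunobu esterification with acid 23 (PPh3, diisopropyl azodicarboxylate, toluene, 0 °C) should invert C8 and install the side chain in one operation. It reaches target 24 without passing through 20 and 21 and makes no new compound (F0).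

Further compounds
F1 | step 8 | (4S,5R,6R,9R,10R)-1-(tert-butyldimethylsilyloxy)-5,6:9,10-diepoxy-6,10-dimethyl-2,3-dimethylidenetridec-12-en-4-ol | C=CC[C@@]1(C)O[C@@H]1CC[C@@]1(C)O[C@@H]1[C@@H](O)C(=C)C(=C)CO[Si](C)(C)C(C)(C)C
F2 | step 8 | (4S,5R,6R,9R,10R)-5,6:9,10-diepoxy-6,10-dimethyl-2,3-dimethylidenetridec-12-ene-1,4-diol | C=CC[C@@]1(C)O[C@@H]1CC[C@@]1(C)O[C@@H]1[C@@H](O)C(=C)C(=C)CO
F3 | step 8 | (5S)-3,4-dimethylidene-5-[(2R,3R)-3-methyl-3-{2-[(2R,3R)-3-methyl-3-(prop-2-en-1-yl)oxiran-2-yl]ethyl}oxiran-2-yl]oxolan-2-one | C=CC[C@@]1(C)O[C@@H]1CC[C@@]1(C)O[C@@H]1[C@H]2OC(=O)C(=C)C2=C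
F4 | step 11 | (6R,8R)-1R,10R:4R,5R:7,8-triepoxygermacr-11(13)-en-12,6-olide (7,8-oxirane on the H6 face) | C=C1[C@@]2(O4)[C@H]4C[C@@]3(C)O[C@@H]3CC[C@@]3(C)O[C@@H]3[C@H]2OC1=O
F0 | step 15 | none | none
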